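## Structural features

The target is a flavonol: a benzene ring A fused to a 4-pyranone ring C (a 4H-chromen-4-one), with a 2,5-dihydroxyphenyl ring B joined to C2 by a single C–C bond and a hydroxyl on C3. Ring A is fully substituted: C4a and C8a are the fusion carbons and C5 to C8 carry OH, OMe, OMe and OMe, so four contiguous oxygens must be placed and the one at C5 kept distinct from the other three. The molecule has no stereocentre, so no relative or absolute configuration has to be controlled. The fragile parts are the ring B hydroquinone, which air can oxidise to a quinone that the neighbouring 3-hydroxyl could then attack, and the chelating 3-hydroxy-4-pyranone/5-hydroxyl array; both argue for releasing all phenols in the last step. The real difficulty is ring A, a hexasubstituted benzene whose oxygen pattern must be set regiospecifically, together with the C3–O bond, which a plain diketone cyclisation does not deliver. The key step uses the fact that O5 and O8 are para to each other: with O8 unmethylated, ring A is a hydroquinone whose quinone form has a single C–H carbon, C8a, that is β to both the C5 quinone carbonyl and the C4 ketone, so a side-chain enol oxygen can bond to it and close ring C through C8a–O1.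

## Logic of the disconnections

17 to 16: the three benzylic C–O bonds (at O5, O2' and O5') are cut. The free ring B hydroquinone and the chelated 5-hydroxyl are the most oxidation-prone groups, so they are released last in one neutral operation. Every earlier intermediate then carries at most one free hydroxyl. The forward step must cleave three aryl benzyl ethers without touching C2=C3 or the methyl ethers, and the product must be kept from air.

16 to 14: the C3–O bond is cut. C3 is the only unfunctionalised carbon of ring C, and in a fully O-protected flavone the C2=C3 bond is the π bond most open to an electrophilic oxygen-transfer reagent. The gain is that the precursor is an ordinary flavone, so no oxygen is needed on the diketone methylene. The forward step must epoxidise C2=C3 in preference to the electron-rich arenes, which is why no free phenol may be present, and epoxide 15 must isomerise to the enol.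

14 to 13 to 12: the O5–CH2Ph and O8–CH3 bonds are cut. Both are plain O-alkylations, told apart by the hydrogen bond between the 5-hydroxyl and the C4 carbonyl. This uncovers the 5,8-hydroquinone of 12, the pattern the key step produces. The methylation must stop at the non-chelated 8-hydroxyl, and the benzylation of the chelated hydroxyl needs forcing conditions.

12 to 9: the C8a–O1 bond is cut. Ring A of 12 is a hydroquinone, its quinone 10 has its only C–H carbon exactly where O1 must be attached, and the bond can therefore be made from a C–H without a halogen or a sixth pre-installed substituent. Ring C opens to a 1,3-diketone on a pentasubstituted benzene. The forward step must oxidise 9 to 10, deliver the enol oxygen (not the central carbon) to C8a, and return any over-oxidised 11 to 12.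

9 to 3 and 8: the C–C bond between the diketone methylene and the ring B carbonyl (future C2–C3) is cut, a Claisen-type retron. This divides the molecule into two aromatic pieces of similar size. The forward step needs C-acylation of a polyanion in preference to O-acylation of its phenoxides, under strict exclusion of air.

8 to 7 to 4 and 5: the acyl C–Cl bond and the two benzylic O–C bonds are cut, and the carboxyl group is traced back through 6 to a methyl ester. This leads back to a stock dihydroxybenzoate ester and an alkyl halide. Both benzyl groups delivered are kept and none is spent on the carboxyl group. The only demand is that the methyl ester be saponified without touching the two aryl benzyl ethers.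

3 to 1: the C5–O bond of the acetophenone ring is cut. C5 is para to the phenolic hydroxyl of 1 and is the position a persulfate oxidation hydroxylates, passing through sulfate 2. The gain is a stock acetophenone that already holds the acetyl group and three of the four ring A oxygens in the right places. The forward step must be para-selective and must not degrade the hydroquinone formed.

## Other disconnections considered

Alternative 1: The cut is the C2=C3 double bond, and the product of the key step is 5-(benzyloxy)-2-[2,5-bis(benzyloxy)phenyl]-6,7,8-trimethoxy-4H-chromen-4-one A1, the same compound as 14. In the forward step the stabilised ylide carbon of 3-(benzyloxy)-4,5,6-trimethoxy-2-[2-(triphenyl-λ5-phosphanylidene)acetyl]phenyl 2,5-bis(benzyloxy)benzoate A2 would attack the neighbouring aryl ester carbonyl, and collapse of the oxaphosphetane with loss of the phosphine oxide would close ring C.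
- In favour: the closure is thermal and neutral, it is an established flavone synthesis, ring A undergoes no redox change, and the 5-O-benzyl group is already in place.
- Against: A2 has to come from 1-[2-(benzyloxy)-6-hydroxy-3,4,5-trimethoxyphenyl]ethan-1-one A3, in which all six ring positions are substituted and the two ortho oxygens are differentiated. The difficulty of ring A is thereby moved into the starting material. A3 would also need α-bromination next to a very electron-rich ring, phosphonium salt formation and aroylation of a hindered chelated phenol.
- Comparison: both plans close ring C; this one makes a C=C bond from two carbonyl-level carbons, the chosen one a C–O bond from a C–H. On mechanistic precedent the alternative is the better of the two. On the endgame it is equal, since A1 enters the chosen route at 14 and shares steps 8 and 9. On step economy it is expected to be worse, because A3 costs several steps more than 3, which is one step from a stock compound.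

Alternative 2: The cut is C4a–C5, with ring A built last, and the product of the key step is 3-(benzyloxy)-2-[2,5-bis(benzyloxy)phenyl]-5-hydroxy-6,7,8-trimethoxy-4H-chromen-4-one A4. Its precursor, 4-{5-(benzyloxy)-6-[2,5-bis(benzyloxy)phenyl]-4-oxo-4H-pyran-2-yl}-2,3,4-trimethoxycyclobut-2-en-1-one A5, would come from addition of the 6-lithio derivative of 3-(benzyloxy)-2-[2,5-bis(benzyloxy)phenyl]-4H-pyran-4-one A7 to 3,4-dimethoxycyclobut-3-ene-1,2-dione A6, followed by O-methylation. On heating, A5 should open to a dienylketene whose ketene carbon bonds to the pyranone C–H carbon in a 6π closure, and tautomerisation would give the 5-hydroxychromone.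
- In favour: the four contiguous oxygens of ring A arrive with unambiguous regiochemistry and already differentiated (free 5-hydroxyl, three methyl ethers), and the C3 oxygen is carried as a benzyl ether. A4 would be a single hydrogenolysis from 17, which is a better endgame than the chosen plan (one step after the key step against four).
- Against: A7 needs its own multistep synthesis. Its lithiation next to the ring oxygen must compete with addition to the conjugated carbonyl. A hindered tertiary alkoxide must be methylated. The closure needs about 140 °C and uses a vinylogous ester double bond as the 2π partner.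
- Comparison: structurally this is a convergent union of a ring B/C piece with a four-carbon ring A synthon. The pericyclic cascade is well known for 4-aryl- and 4-alkenylcyclobutenones, but its use on a 4-pyranone is an extension of precedent, so on mechanistic certainty the two plans are about equal. The step count is expected to be similar or higher overall, because the steps saved at the end are spent on A7.

Alternative 3: The cut is C4–C4a, and the product of the key step is 2-[2,5-bis(benzyloxy)phenyl]-5-hydroxy-6,7,8-trimethoxy-4H-chromen-4-one A8, the same compound as 13. (2Z)-3-[2,5-Bis(benzyloxy)phenyl]-3-(5-hydroxy-2,3,4-trimethoxyphenoxy)prop-2-enoic acid A9 would be made by conjugate addition of one hydroxyl of the symmetrical 4,5,6-trimethoxybenzene-1,3-diol A10 to ethyl 3-[2,5-bis(benzyloxy)phenyl]prop-2-ynoate A11 and saponification. Activation of A9 as a mixed anhydride would then acylate the one free carbon of ring A, which lies between two oxygens.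
- In favour: the symmetry of A10 removes any regiochemical question, the acylated carbon is the most nucleophilic position available, and no redox change or selective methylation of ring A is needed.
- Against: A10 is not a stock chemical and needs several steps, and mono- must be secured over bis-addition to the alkyne. Only the Z acid can close ring C, since the E isomer would place the acid next to ring B and favour an indenone. The strongly acidic acylating medium endangers the benzyl ethers on the electron-rich ring B and would transiently acylate the free phenol, which deactivates ring A.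
- Comparison: this plan makes the C–C bond of ring C and keeps ring A at one oxidation level. Friedel–Crafts closure of aryloxyacrylic acids to chromones is better precedented than the chosen oxa-Michael closure, a point on which the alternative is the better. Downstream it is equal, as A8 shares steps 7 to 9. Upstream it is expected to be longer because of A10 and A11.

Key step: step 5

Remark on the chemistry: 9 and 12 map atom for atom onto each other and onto the target and are used as drawn; because 12 is itself an oxidisable hydroquinone, the key step is run with excess oxidant and a reductive work-up; the chelated 5-hydroxyl is benzylated before the C3 oxidation because dimethyldioxirane attacks free, electron-rich phenols (epoxide 15 is racemic and its stereocentres vanish in the same step); ring B is taken from the commercial methyl ester 4, and each molecule of 7 holds two benzyl groups from benzyl bromide.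

## Steps

Step 1
Reactants: 1 1-(2-hydroxy-3,4-dimethoxyphenyl)ethan-1-one
Product: 3 1-(2,5-dihydroxy-3,4-dimethoxyphenyl)ethan-1-one, via aryl sulfate 2 (not isolated)
Conditions: K2S2O8 (1.1 equiv), aq. KOH, 15–20 °C; then HCl, 90 °C
Reagents that add atoms: potassium peroxodisulfate, [K+].[K+].[O-]S(=O)(=O)OOS(=O)(=O)[O-]
Why: Elbs persulfate oxidation: the phenoxide attacks a peroxide oxygen through its para carbon (C5, the only position open to this mode) to give sulfate 2, which acid hydrolyses to the hydroquinone. The reaction is established for ortho-hydroxyacetophenones, should proceed with modest conversion, and unreacted 1 is recovered by extraction before the hydrolysis.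

Step 2
Reactants: 4 methyl 2,5-dihydroxybenzoate; 5 benzyl bromide
Product: 7 2,5-bis(benzyloxy)benzoic acid, via methyl ester 6 (not isolated)
Conditions: BnBr (2.3 equiv), K2CO3 (3 equiv), DMF, 60 °C; then aq. NaOH, MeOH, 70 °C; HCl
Reagents that add atoms: benzyl bromide, BrCc1ccccc1; sodium hydroxide, [Na+].[OH-]
Why: Williamson benzylation of both phenols of 4 consumes two molecules of benzyl bromide per molecule of 4 (one counted as reactant 5, the other as the reagent named above) and gives methyl ester 6. Saponification then cleaves only the methyl ester, because aryl benzyl ethers are inert to hydroxide, and the hydroxide oxygen ends up in the carboxyl group of 7.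

Step 3
Reactants: 7 2,5-bis(benzyloxy)benzoic acid
Product: 8 2,5-bis(benzyloxy)benzoyl chloride
Conditions: (COCl)2 (1.5 equiv), DMF (cat.), CH2Cl2, 0 °C to rt; evaporate, use crude
Reagents that add atoms: oxalyl chloride, ClC(=O)C(=O)Cl
Why: Standard acid chloride formation through the chloroiminium intermediate, under conditions that leave aryl benzyl ethers untouched.

Step 4
Reactants: 3 1-(2,5-dihydroxy-3,4-dimethoxyphenyl)ethan-1-one; 8 2,5-bis(benzyloxy)benzoyl chloride
Product: 9 1-[2,5-bis(benzyloxy)phenyl]-3-(2,5-dihydroxy-3,4-dimethoxyphenyl)propane-1,3-dione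
Conditions: LiN(SiMe3)2 (4.2 equiv), THF, −78 to −10 °C; 8 (1.0 equiv), −78 °C to rt; cold aq. HCl; Ar, degassed solvents
Reagents that add atoms: none
Why: Claisen-type C-aroylation of the lithium trianion (two phenoxides and the ketone enolate), a known route to hydroxylated 1,3-diaryl-1,3-diketones: the enolate carbon is the most nucleophilic site and the fourth equivalent of base deprotonates the product, which prevents a second acylation. The cold acidic quench should not bring about cyclodehydration, which needs hot strong acid.

Step 5
Reactants: 9 1-[2,5-bis(benzyloxy)phenyl]-3-(2,5-dihydroxy-3,4-dimethoxyphenyl)propane-1,3-dione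
Product: 12 2-[2,5-bis(benzyloxy)phenyl]-5,8-dihydroxy-6,7-dimethoxy-4H-chromen-4-one, via acylquinone 10 (not isolated), via flavone-5,8-quinone 11 (not isolated)
Conditions: Ag2O (3 equiv), Na2SO4, CH2Cl2 (0.02 M), rt, dark; filter; aq. Na2S2O4, EtOAc
Reagents that add atoms: none
Why: Proposed new method: Ag2O dehydrogenates the hydroquinone of 9 to acylquinone 10, in which the ring C–H carbon (future C8a) is the β-carbon of both the C5 quinone carbonyl and the C4 ketone, and the oxygen of the enolised diketone adds to it in an intramolecular oxa-Michael addition (equivalently an oxa-6π closure of the dienone tautomer), after which enolisation restores ring A as the hydroquinone 12; the closest known reaction type is the oxidative cyclisation of 2,5-dihydroxybenzophenones carrying a 2'-hydroxyl to xanthones through the acylquinone, with a 1,3-diketone enol taking the place of the phenol. Ring C closes in the 6-endo-trig mode and the only skeletal bond formed is C8a–O1. No stereocentre is created. Since 12 is itself an oxidisable hydroquinone, excess Ag2O should carry it on to quinone 11, and the Na2S2O4 wash returns 11 to 12, so the oxidant need not be metered. The step needs O- over C-attack and C8a over C6 or C7: attack by the central carbon would form a four-membered ring, and C6 and C7 lie out of reach of the tethered oxygen and are methoxyl-bearing vinylogous ester carbons, whereas C8a is unsubstituted and doubly activated. The classical cyclodehydration through the ortho hydroxyl, which would give the isomeric 6-hydroxy-7,8-dimethoxyflavone, is excluded because no acid is present and that oxygen is a quinone carbonyl while the ring closes. Dilute, anhydrous conditions disfavour addition of a second diketone molecule or of water to 10.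

Step 6
Reactants: 12 2-[2,5-bis(benzyloxy)phenyl]-5,8-dihydroxy-6,7-dimethoxy-4H-chromen-4-one
Product: 13 2-[2,5-bis(benzyloxy)phenyl]-5-hydroxy-6,7,8-trimethoxy-4H-chromen-4-one
Conditions: MeI (1.1 equiv), K2CO3 (1.5 equiv), acetone, rt, Ar
Reagents that add atoms: iodomethane, CI
Why: Williamson methylation: the 5-hydroxyl is locked in a hydrogen bond to the C4 carbonyl and is far less nucleophilic, so a slight excess of iodomethane at room temperature should alkylate only the 8-hydroxyl. Argon protects the hydroquinone from base-promoted air oxidation.

Step 7
Reactants: 13 2-[2,5-bis(benzyloxy)phenyl]-5-hydroxy-6,7,8-trimethoxy-4H-chromen-4-one; 5 benzyl bromide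
Product: 14 5-(benzyloxy)-2-[2,5-bis(benzyloxy)phenyl]-6,7,8-trimethoxy-4H-chromen-4-one
Conditions: BnBr (1.5 equiv), K2CO3 (3 equiv), KI (cat.), DMF, 70 °C
Reagents that add atoms: none
Why: Forcing Williamson benzylation of the chelated 5-hydroxyl, standard in flavone chemistry. It removes the last free phenol before the oxidation at C3 and adds no deprotection step, because the group leaves in step 9 with the others.

Step 8
Reactants: 14 5-(benzyloxy)-2-[2,5-bis(benzyloxy)phenyl]-6,7,8-trimethoxy-4H-chromen-4-one
Product: 16 5-(benzyloxy)-2-[2,5-bis(benzyloxy)phenyl]-3-hydroxy-6,7,8-trimethoxy-4H-chromen-4-one, via flavone 2,3-epoxide 15 (not isolated)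
Conditions: DMDO (3 equiv, acetone solution), CH2Cl2, 0 °C to rt, dark; evaporate; p-TsOH (cat.), CH2Cl2, rt
Reagents that add atoms: dimethyldioxirane, CC1(C)OO1
Why: Dimethyldioxirane epoxidation of the C2=C3 bond of an alkoxy-protected flavone gives the racemic, necessarily cis-fused epoxide 15. Acid opens it at C2 (cation stabilised by O1 and ring B) and loss of H3 gives the 3-hydroxyflavone, a known flavone-to-flavonol conversion. Ring A has no free position and no free phenol, which should limit arene oxidation.

Step 9
Reactants: 16 5-(benzyloxy)-2-[2,5-bis(benzyloxy)phenyl]-3-hydroxy-6,7,8-trimethoxy-4H-chromen-4-one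
Product: 17 2-(2,5-dihydroxyphenyl)-3,5-dihydroxy-6,7,8-trimethoxy-4H-chromen-4-one
Conditions: H2 (1 atm), Pd/C (10%), EtOAc–MeOH, rt; filtration and concentration under Ar
Reagents that add atoms: none
Why: Catalytic hydrogenolysis cleaves the three aryl benzyl ethers. The C2=C3 bond of a flavonol is part of a vinylogous ester and should not be reduced at atmospheric pressure, and the methyl ethers are inert. The product is isolated without exposure to air.

## Compound list

1 | 1-(2-hydroxy-3,4-dimethoxyphenyl)ethan-1-one | CC(=O)c1ccc(OC)c(OC)c1O | starting material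
2 | potassium 5-acetyl-4-hydroxy-2,3-dimethoxyphenyl sulfate | CC(=O)c1cc(OS(=O)(=O)[O-])c(OC)c(OC)c1O.[K+] | intermediate
3 | 1-(2,5-dihydroxy-3,4-dimethoxyphenyl)ethan-1-one | CC(=O)c1cc(O)c(OC)c(OC)c1O | intermediate
4 | methyl 2,5-dihydroxybenzoate | COC(=O)c1cc(O)ccc1O | starting material
5 | benzyl bromide | BrCc1ccccc1 | starting material
6 | methyl 2,5-bis(benzyloxy)benzoate | COC(=O)c1cc(OCc2ccccc2)ccc1OCc1ccccc1 | intermediate
7 | 2,5-bis(benzyloxy)benzoic acid | O=C(O)c1cc(OCc2ccccc2)ccc1OCc1ccccc1 | intermediate
8 | 2,5-bis(benzyloxy)benzoyl chloride | O=C(Cl)c1cc(OCc2ccccc2)ccc1OCc1ccccc1 | intermediate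
9 | 1-[2,5-bis(benzyloxy)phenyl]-3-(2,5-dihydroxy-3,4-dimethoxyphenyl)propane-1,3-dione | COc1c(O)c(C(=O)CC(=O)c2cc(OCc3ccccc3)ccc2OCc2ccccc2)cc(O)c1OC | intermediate
10 | 2-{3-[2,5-bis(benzyloxy)phenyl]-3-oxopropanoyl}-5,6-dimethoxycyclohexa-2,5-diene-1,4-dione | COC1=C(OC)C(=O)C(C(=O)CC(=O)c2cc(OCc3ccccc3)ccc2OCc2ccccc2)=CC1=O | intermediate
11 | 2-[2,5-bis(benzyloxy)phenyl]-6,7-dimethoxy-4H-chromene-4,5,8-trione | COC1=C(OC)C(=O)C2=C(C1=O)OC(=CC2=O)c1cc(OCc2ccccc2)ccc1OCc1ccccc1 | intermediate
12 | 2-[2,5-bis(benzyloxy)phenyl]-5,8-dihydroxy-6,7-dimethoxy-4H-chromen-4-one | COc1c(O)c2oc(-c3cc(OCc4ccccc4)ccc3OCc3ccccc3)cc(=O)c2c(O)c1OC | intermediate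
13 | 2-[2,5-bis(benzyloxy)phenyl]-5-hydroxy-6,7,8-trimethoxy-4H-chromen-4-one | COc1c(OC)c(O)c2c(=O)cc(-c3cc(OCc4ccccc4)ccc3OCc3ccccc3)oc2c1OC | intermediate
14 | 5-(benzyloxy)-2-[2,5-bis(benzyloxy)phenyl]-6,7,8-trimethoxy-4H-chromen-4-one | COc1c(OC)c(OCc2ccccc2)c2c(=O)cc(-c3cc(OCc4ccccc4)ccc3OCc3ccccc3)oc2c1OC | intermediate
15 | 6-(benzyloxy)-1a-[2,5-bis(benzyloxy)phenyl]-3,4,5-trimethoxy-1a,7a-dihydro-7H-oxireno[2,3-b]chromen-7-one (racemic, cis-fused 2,3-epoxide of 14) | COc1c(OC)c(OCc2ccccc2)c2c(c1OC)OC1(c3cc(OCc4ccccc4)ccc3OCc3ccccc3)OC1C2=O | intermediate
16 | 5-(benzyloxy)-2-[2,5-bis(benzyloxy)phenyl]-3-hydroxy-6,7,8-trimethoxy-4H-chromen-4-one | COc1c(OC)c(OCc2ccccc2)c2c(=O)c(O)c(-c3cc(OCc4ccccc4)ccc3OCc3ccccc3)oc2c1OC | intermediate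
17 | 2-(2,5-dihydroxyphenyl)-3,5-dihydroxy-6,7,8-trimethoxy-4H-chromen-4-one | COc1c(OC)c(O)c2c(=O)c(O)c(-c3cc(O)ccc3O)oc2c1OC | target

## Step count and least certain steps

Total: 9 steps. Longest linear sequence: 8 steps (from 4 through steps 2, 3, 4, 5, 6, 7, 8 and 9); the ring A branch from 1 joins at step 4.

Step 5 (key step, proposed new method). What may go wrong: intermolecular conjugate addition of the diketone carbon of one molecule to the acylquinone of another, competing with ring closure; addition of adventitious water to the acylquinone or displacement of a methoxyl on it; and slow closure because the enol is held in an internal hydrogen bond away from C8a. The fallback uses known chemistry, sets out from 3 and returns to the route at 14. The non-chelated hydroxyl of 3 is methylated (MeI, K2CO3, acetone, rt) to 1-(2-hydroxy-3,4,5-trimethoxyphenyl)ethan-1-one F1, and the chelated hydroxyl is then benzylated with 5 (K2CO3, DMF, 70 °C) to 1-[2-(benzyloxy)-3,4,5-trimethoxyphenyl]ethan-1-one F2. N-Bromosuccinimide in MeCN should brominate the only free ring carbon to give 1-[2-(benzyloxy)-6-bromo-3,4,5-trimethoxyphenyl]ethan-1-one F3. Claisen aroylation of its lithium enolate (LiN(SiMe3)2, THF, −78 °C) with 8 would give 1-[2-(benzyloxy)-6-bromo-3,4,5-trimethoxyphenyl]-3-[2,5-bis(benzyloxy)phenyl]propane-1,3-dione F4. Intramolecular Ullmann-type O-arylation of the diketone enolate (CuI cat., K2CO3, DMF, 100 °C), a known flavone-forming reaction of 1-(2-bromoaryl)-1,3-diketones, then closes the same C8a–O1 bond and gives 14. This replaces steps 4 to 7 with five steps and gives up the dehydrogenative closure for a halogen-based one.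

Step 8. What may go wrong: oxidation of the electron-rich aromatic rings or of benzylic C–H bonds by the dioxirane, competing with a slow epoxidation of a C2=C3 bond that is twisted out of conjugation by the 2'-substituent. The fallback sets out from 14 and returns at 16: C3 is lithiated with LiN(iPr)2 (THF, −78 °C), a known metalation of alkoxy-flavones, the anion is trapped with B(OMe)3 to give dimethyl {5-(benzyloxy)-2-[2,5-bis(benzyloxy)phenyl]-6,7,8-trimethoxy-4-oxo-4H-chromen-3-yl}boronate F5, and this is oxidised in the same flask with H2O2/AcOH to 16.

Step 4. What may go wrong: O-aroylation at the non-chelated phenoxide in place of C-acylation, and air oxidation of the very electron-rich trianion. The fallback sets out from 3 and returns at 9. Both hydroxyls are aroylated with 8 (2.2 equiv, pyridine) to 2-acetyl-5,6-dimethoxy-1,4-phenylene bis[2,5-bis(benzyloxy)benzoate] F6. Baker–Venkataraman rearrangement (KOH, pyridine, 50 °C) moves the ortho aroyl group to the acetyl carbon and gives 5-{3-[2,5-bis(benzyloxy)phenyl]-3-oxopropanoyl}-4-hydroxy-2,3-dimethoxyphenyl 2,5-bis(benzyloxy)benzoate F7. The remaining aryl ester is cleaved with LiOH in degassed THF–H2O at rt to give 9, with 7 recovered for recycling.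

Step 1. What may go wrong: low conversion and oxidative degradation to dark polymeric material, the usual weakness of persulfate oxidations. The fallback sets out from 1 and returns at 3. Duff formylation (hexamethylenetetramine, CF3CO2H, 80 °C) at C5, para to the hydroxyl whose two ortho positions are blocked, gives 5-acetyl-4-hydroxy-2,3-dimethoxybenzaldehyde F8. Baeyer–Villiger (Dakin-type) oxidation of the aldehyde with 3-chloroperbenzoic acid in CH2Cl2 gives 5-acetyl-4-hydroxy-2,3-dimethoxyphenyl formate F9, and methanolysis (HCl, MeOH, rt) releases 3.

Step 9. What may go wrong: incomplete cleavage at the crowded 2'-O-benzyl position during a prolonged heterogeneous reaction, and air oxidation of the liberated ring B hydroquinone during filtration, followed by attack of the 3-hydroxyl on the resulting quinone. The fallback sets out from 16 and returns at 17: homogeneous Lewis-acid debenzylation with BCl3 and pentamethylbenzene as cation scavenger (CH2Cl2, −78 °C, methanol quench under Ar). The methyl ethers should survive at this temperature. This fallback makes no new compound and is entered as F0.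

## Further compounds

F1 | step 5 | 1-(2-hydroxy-3,4,5-trimethoxyphenyl)ethan-1-one | CC(=O)c1cc(OC)c(OC)c(OC)c1O
F2 | step 5 | 1-[2-(benzyloxy)-3,4,5-trimethoxyphenyl]ethan-1-one | CC(=O)c1cc(OC)c(OC)c(OC)c1OCc1ccccc1
F3 | step 5 | 1-[2-(benzyloxy)-6-bromo-3,4,5-trimethoxyphenyl]ethan-1-one | CC(=O)c1c(Br)c(OC)c(OC)c(OC)c1OCc1ccccc1
F4 | step 5 | 1-[2-(benzyloxy)-6-bromo-3,4,5-trimethoxyphenyl]-3-[2,5-bis(benzyloxy)phenyl]propane-1,3-dione | O=C(CC(=O)c1cc(OCc2ccccc2)ccc1OCc1ccccc1)c1c(Br)c(OC)c(OC)c(OC)c1OCc1ccccc1
F5 | step 8 | dimethyl {5-(benzyloxy)-2-[2,5-bis(benzyloxy)phenyl]-6,7,8-trimethoxy-4-oxo-4H-chromen-3-yl}boronate | COB(OC)c1c(-c2cc(OCc3ccccc3)ccc2OCc2ccccc2)oc2c(OC)c(OC)c(OC)c(OCc3ccccc3)c2c1=O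
F6 | step 4 | 2-acetyl-5,6-dimethoxy-1,4-phenylene bis[2,5-bis(benzyloxy)benzoate] | CC(=O)c1cc(OC(=O)c2cc(OCc3ccccc3)ccc2OCc2ccccc2)c(OC)c(OC)c1OC(=O)c1cc(OCc2ccccc2)ccc1OCc1ccccc1
F7 | step 4 | 5-{3-[2,5-bis(benzyloxy)phenyl]-3-oxopropanoyl}-4-hydroxy-2,3-dimethoxyphenyl 2,5-bis(benzyloxy)benzoate | COc1c(OC(=O)c2cc(OCc3ccccc3)ccc2OCc2ccccc2)cc(C(=O)CC(=O)c2cc(OCc3ccccc3)ccc2OCc2ccccc2)c(O)c1OC
F8 | step 1 | 5-acetyl-4-hydroxy-2,3-dimethoxybenzaldehyde | CC(=O)c1cc(C=O)c(OC)c(OC)c1O
F9 | step 1 | 5-acetyl-4-hydroxy-2,3-dimethoxyphenyl formate | CC(=O)c1cc(OC=O)c(OC)c(OC)c1O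
F0 | step 9 | none | none
A1 | alternative 1 | 5-(benzyloxy)-2-[2,5-bis(benzyloxy)phenyl]-6,7,8-trimethoxy-4H-chromen-4-one | COc1c(OC)c(OCc2ccccc2)c2c(=O)cc(-c3cc(OCc4ccccc4)ccc3OCc3ccccc3)oc2c1OC
A2 | alternative 1 | 3-(benzyloxy)-4,5,6-trimethoxy-2-[2-(triphenyl-λ5-phosphanylidene)acetyl]phenyl 2,5-bis(benzyloxy)benzoate | COc1c(OC)c(OCc2ccccc2)c(C(=O)C=P(c2ccccc2)(c2ccccc2)c2ccccc2)c(OC(=O)c2cc(OCc3ccccc3)ccc2OCc2ccccc2)c1OC
A3 | alternative 1 | 1-[2-(benzyloxy)-6-hydroxy-3,4,5-trimethoxyphenyl]ethan-1-one | CC(=O)c1c(O)c(OC)c(OC)c(OC)c1OCc1ccccc1
A4 | alternative 2 | 3-(benzyloxy)-2-[2,5-bis(benzyloxy)phenyl]-5-hydroxy-6,7,8-trimethoxy-4H-chromen-4-one | COc1c(OC)c(O)c2c(=O)c(OCc3ccccc3)c(-c3cc(OCc4ccccc4)ccc3OCc3ccccc3)oc2c1OC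
A5 | alternative 2 | 4-{5-(benzyloxy)-6-[2,5-bis(benzyloxy)phenyl]-4-oxo-4H-pyran-2-yl}-2,3,4-trimethoxycyclobut-2-en-1-one (racemic) | COC1=C(OC)C(OC)(c2cc(=O)c(OCc3ccccc3)c(-c3cc(OCc4ccccc4)ccc3OCc3ccccc3)o2)C1=O
A6 | alternative 2 | 3,4-dimethoxycyclobut-3-ene-1,2-dione | COC1=C(OC)C(=O)C1=O
A7 | alternative 2 | 3-(benzyloxy)-2-[2,5-bis(benzyloxy)phenyl]-4H-pyran-4-one | O=c1ccoc(-c2cc(OCc3ccccc3)ccc2OCc2ccccc2)c1OCc1ccccc1
A8 | alternative 3 | 2-[2,5-bis(benzyloxy)phenyl]-5-hydroxy-6,7,8-trimethoxy-4H-chromen-4-one | COc1c(OC)c(O)c2c(=O)cc(-c3cc(OCc4ccccc4)ccc3OCc3ccccc3)oc2c1OC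
A9 | alternative 3 | (2Z)-3-[2,5-bis(benzyloxy)phenyl]-3-(5-hydroxy-2,3,4-trimethoxyphenoxy)prop-2-enoic acid | OC(=O)/C=C(\Oc1cc(O)c(OC)c(OC)c1OC)c1cc(OCc2ccccc2)ccc1OCc1ccccc1
A10 | alternative 3 | 4,5,6-trimethoxybenzene-1,3-diol | COc1c(O)cc(O)c(OC)c1OC
A11 | alternative 3 | ethyl 3-[2,5-bis(benzyloxy)phenyl]prop-2-ynoate | CCOC(=O)C#Cc1cc(OCc2ccccc2)ccc1OCc1ccccc1
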